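Target 17 ← α-bromo enone 16 (reversible carbonyl reduction sets C3 trans to the C4 bromine) ← enone 14 (α′-bromination sets C4) ← spirotriene 11 (diimide, desilylation, oxidation).
Ring B and the spiro centre C6 are made together: C6–C11 by 6π electrocyclization of (Z)-triene 10, which arises by [1,5]-H shift from vinylallene 9, itself made by forming C8–C9 in a Suzuki–Miyaura coupling of allenylboronate 6 with (E)-2,3-dibromobut-2-ene 8.
Enabling feature: ring B is a cyclohexene whose C9(CH3)=C10(Br) bond is flanked by the C11 methylene on spiro C6; one extra C7=C8 bond makes it a cyclohexa-1,3-diene, the retron of a triene whose termini are C11 (a methyl group of 8) and C6 (the hindered C1 carbonyl carbon of ketoisophorone, converted into an exocyclic allene terminus).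
Ring A is bought as ketoisophorone 1; its C3 carbinol (asymmetric transfer hydrogenation) is the only external source of chirality, relays to C6 in the key step, and is then erased and reset.
Order of rings: ring A (purchased), then ring B (step 6).

Key step: step 6

Remark: the spiro skeleton is numbered C1–C5 (ring A), C6 (spiro), C7–C11 (ring B) and atoms of open-chain precursors are called by the numbers they receive in it; the carbinol epimer of 4/5 and the allene axis of 6 and 9 are not controlled because both are erased in step 6 (SMILES of 4/5 show the expected major epimer, those of 6 and 9 leave the axis open); the (S,S)-ligand in step 1 is assumed to give the (4S)-carbinol, otherwise its enantiomer is used.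

Step 1
Reactants: 1 2,6,6-trimethylcyclohex-2-ene-1,4-dione (ketoisophorone)
Product: 2 (4S)-4-hydroxy-2,6,6-trimethylcyclohex-2-en-1-one
Conditions: RuCl[(S,S)-TsDPEN](p-cymene) (0.5 mol %), HCO2H–Et3N (5:2), CH2Cl2, rt
Reagents that add atoms: none
Why: Noyori asymmetric transfer hydrogenation should reduce only the less hindered C4 carbonyl (flanked by CH= and CH2) and leave the C1 carbonyl between C(CH3)= and C(CH3)2 untouched, the (S,S)-ligand delivering hydride through the usual CH/π-organized six-membered transition state to give the (4S)-carbinol, the single external source of chirality of the route.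

Step 2
Reactants: 2 (4S)-4-hydroxy-2,6,6-trimethylcyclohex-2-en-1-one
Product: 3 (4S)-4-[(tert-butyldimethylsilyl)oxy]-2,6,6-trimethylcyclohex-2-en-1-one
Conditions: TBSCl, imidazole, DMF, rt
Reagents that add atoms: tert-butyldimethylsilyl chloride, CC(C)(C)[Si](C)(C)Cl
Why: Standard silyl ether formation masks the allylic alcohol for the organolithium, copper and palladium steps and provides the bulky pseudo-equatorial group that later fixes the conformation of ring A; the stereocentre is untouched.

Step 3
Reactants: 3 (4S)-4-[(tert-butyldimethylsilyl)oxy]-2,6,6-trimethylcyclohex-2-en-1-one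
Product: 5 methyl (1R,4S)-4-[(tert-butyldimethylsilyl)oxy]-1-ethynyl-2,6,6-trimethylcyclohex-2-en-1-yl carbonate, via lithium propargylic alkoxide 4 (not isolated)
Conditions: HC≡CH (excess), n-BuLi, THF, −78 °C; add 3, −78 → 0 °C; then ClCO2Me, 0 °C → rt
Reagents that add atoms: acetylene, C#C; methyl chloroformate, COC(=O)Cl
Why: 1,2-Addition of lithium acetylide to the hindered enone carbonyl followed by O-acylation of the tertiary alkoxide gives the propargylic carbonate in one flask; the carbinol centre should form mainly by attack anti to the pseudo-axial C6 methyl (ethynyl cis to OTBS), but both epimers are carried on because this centre is erased in steps 4 and 6.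

Step 4
Reactants: 5 methyl (1R,4S)-4-[(tert-butyldimethylsilyl)oxy]-1-ethynyl-2,6,6-trimethylcyclohex-2-en-1-yl carbonate
Product: 6 tert-butyldimethyl{[(1S)-3,5,5-trimethyl-4-[2-(4,4,5,5-tetramethyl-1,3,2-dioxaborolan-2-yl)ethenylidene]cyclohex-2-en-1-yl]oxy}silane
Conditions: CuCl (10 mol %), Xantphos (10 mol %), NaOtBu (15 mol %), B2pin2 (1.5 equiv), THF, rt
Reagents that add atoms: bis(pinacolato)diboron, CC1(C)OB(OC1(C)C)B1OC(C)(C)C(C)(C)O1
Why: Copper-catalysed SN2′ borylation of a propargylic carbonate (borylcupration of the terminal alkyne followed by anti β-elimination of the carbonate, which leaves as CO2 and methoxide) should give the γ,γ-disubstituted allenylboronate because the boryl group is delivered to the unhindered alkyne terminus and not to the congested carbinol carbon; the allene axis needs no control.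

Step 5
Reactants: 7 but-2-yne
Product: 8 (E)-2,3-dibromobut-2-ene
Conditions: Br2 (1.0 equiv), CH2Cl2, −40 °C, dark; distillation
Reagents that add atoms: bromine, BrBr
Why: Electrophilic anti addition of one equivalent of bromine to the alkyne through a bridged bromonium ion gives the (E)-dibromide, in which each methyl group is cis to the bromine on the other carbon, the arrangement the hydrogen shift of step 6 requires.

Step 6
Reactants: 6 tert-butyldimethyl{[(1S)-3,5,5-trimethyl-4-[2-(4,4,5,5-tetramethyl-1,3,2-dioxaborolan-2-yl)ethenylidene]cyclohex-2-en-1-yl]oxy}silane; 8 (E)-2,3-dibromobut-2-ene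
Product: 11 tert-butyl{[(3S,6S)-10-bromo-1,5,5,9-tetramethylspiro[5.5]undeca-1,7,9-trien-3-yl]oxy}dimethylsilane, via vinylallene 9 (not isolated), via (2Z)-triene 10 (not isolated)
Conditions: Pd(OAc)2 (5 mol %), SPhos (10 mol %), K3PO4 (3 equiv), 8 (3 equiv), toluene–H2O, 60 °C; then N-acetylcysteine, BHT, xylene, 140 °C (sealed), same flask
Reagents that add atoms: none
Why: Zerovalent palladium inserts into one C–Br bond of 8, the allenylboronate transmetallates at its CH terminus (the γ,γ-disubstituted terminus blocks the SE2′ path to a propargyl product) and reductive elimination with retention of the alkene geometry forms C8–C9, giving vinylallene 9 in which the CH3 on the CBr carbon is cis to the allene. On warming, 9 should undergo the [1,5]-sigmatropic hydrogen shift typical of vinylallenes, from that methyl to the central allene carbon (C7), which necessarily delivers the (2Z)-triene 10 with a terminal C(Br)=CH2 group, and 10 then closes ring B by a thermal disrotatory 6π electrocyclization between this CH2 (C11) and the exocyclic alkylidene carbon of ring A (C6). The closest known reaction types are the cross-coupling of allenylmetal reagents with alkenyl halides, the vinylallene [1,5]-H shift/6π-electrocyclization cascade, and thermal 6π closures that create a quaternary carbon (allo-ocimene to pyronene type). The new stereocentre C6 is controlled by the C3 silyl ether: OTBS must be pseudo-equatorial (pseudo-axial it would be syn to a C5 methyl), this fixes the ring A conformation, and C11 should bond to the face of C6 anti to the pseudo-axial C5 methyl, that is cis to OTBS, giving (6S). The step needs mono-coupling (excess 8; the remaining bromide sits on a more hindered diene carbon), the Z triene (guaranteed by the cyclic transition state of the H shift) and the absence of other pericyclic outlets, which the substrate secures because C1 and C5 of ring A carry no hydrogen for a [1,7]-H shift and the ring alkene is held s-trans to the exocyclic one, so no 8π or fused 6π mode exists.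

Step 7
Reactants: 11 tert-butyl{[(3S,6S)-10-bromo-1,5,5,9-tetramethylspiro[5.5]undeca-1,7,9-trien-3-yl]oxy}dimethylsilane
Product: 12 tert-butyl{[(3S,6R)-10-bromo-1,5,5,9-tetramethylspiro[5.5]undeca-1,9-dien-3-yl]oxy}dimethylsilane
Conditions: 2-nitrobenzenesulfonylhydrazide (excess), Et3N, CH2Cl2, rt
Reagents that add atoms: none
Why: Diimide reduction (concerted syn transfer of H2 from HN=NH generated from the sulfonylhydrazide) is governed by alkene substitution, so the cis-disubstituted C7=C8 bond should be saturated while the tetrasubstituted bromoalkene, the trisubstituted ring A alkene, the C–Br bond and the silyl ether survive; no stereocentre is created (the C6 descriptor changes only through the priority rules).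

Step 8
Reactants: 12 tert-butyl{[(3S,6R)-10-bromo-1,5,5,9-tetramethylspiro[5.5]undeca-1,9-dien-3-yl]oxy}dimethylsilane
Product: 13 (3S,6R)-10-bromo-1,5,5,9-tetramethylspiro[5.5]undeca-1,9-dien-3-ol
Conditions: TBAF, THF, 0 °C → rt
Reagents that add atoms: none
Why: Fluoride-induced cleavage of the Si–O bond frees the allylic alcohol under conditions that leave the alkenyl bromide and both alkenes untouched.

Step 9
Reactants: 13 (3S,6R)-10-bromo-1,5,5,9-tetramethylspiro[5.5]undeca-1,9-dien-3-ol
Product: 14 (6R)-10-bromo-1,5,5,9-tetramethylspiro[5.5]undeca-1,9-dien-3-one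
Conditions: MnO2 (activated, excess), CH2Cl2, rt
Reagents that add atoms: none
Why: Oxidation of the allylic alcohol on activated MnO2 gives the conjugated enone and deliberately erases the C3 carbinol centre once its relay to C6 is complete, leaving C6 as the only stereocentre.

Step 10
Reactants: 14 (6R)-10-bromo-1,5,5,9-tetramethylspiro[5.5]undeca-1,9-dien-3-one
Product: 16 (4S,6S)-4,10-dibromo-1,5,5,9-tetramethylspiro[5.5]undeca-1,9-dien-3-one, via trimethylsilyl dienol ether 15 (not isolated)
Conditions: LiN(iPr)2, THF, −78 °C; Me3SiCl; then N-bromosuccinimide, −78 → 0 °C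
Reagents that add atoms: N-bromosuccinimide, O=C1CCC(=O)N1Br
Why: Kinetic deprotonation at the only α′ position (C4) and silyl trapping give the cross-conjugated dienol ether, which N-bromosuccinimide brominates at C4 (α-bromination of a silyl enol ether); the C7 methylene arm of ring B should sit pseudo-axial on ring A (ring B tilts away from the C5 gem-dimethyl group and the axial C8–H then pushes the C1 methyl towards the flat C10 side), so it shields one face of C4 in a 1,3-diaxial sense and bromine should enter cis to the C11 methylene, giving the equatorial (4S)-bromide, which should also be the more stable epimer.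

Step 11
Reactants: 16 (4S,6S)-4,10-dibromo-1,5,5,9-tetramethylspiro[5.5]undeca-1,9-dien-3-one
Product: 17 (3S,4S,6S)-4,10-dibromo-1,5,5,9-tetramethylspiro[5.5]undeca-1,9-dien-3-ol
Conditions: Al(OiPr)3 (3 equiv), iPrOH–toluene, acetone (0.1 equiv), 70 °C, to equilibrium
Reagents that add atoms: none
Why: Meerwein–Ponndorf–Verley reduction is selective for the carbonyl group (no loss of the α-bromine, no 1,4-reduction) and reversible, so prolonged exposure should equilibrate the carbinol to the more stable trans-diequatorial bromohydrin, the (3S) epimer, whereas the cis epimer would carry a pseudo-axial OH syn to the axial C5 methyl.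

Compound list
1 | 2,6,6-trimethylcyclohex-2-ene-1,4-dione (ketoisophorone) | CC1=CC(=O)CC(C)(C)C1=O | starting material
2 | (4S)-4-hydroxy-2,6,6-trimethylcyclohex-2-en-1-one | CC1=C[C@@H](O)CC(C)(C)C1=O | intermediate
3 | (4S)-4-[(tert-butyldimethylsilyl)oxy]-2,6,6-trimethylcyclohex-2-en-1-one | CC1=C[C@@H](O[Si](C)(C)C(C)(C)C)CC(C)(C)C1=O | intermediate
4 | lithium (1R,4S)-4-[(tert-butyldimethylsilyl)oxy]-1-ethynyl-2,6,6-trimethylcyclohex-2-en-1-olate (not isolated; major epimer shown) | [Li+].CC1=C[C@@H](O[Si](C)(C)C(C)(C)C)CC(C)(C)[C@@]1([O-])C#C | intermediate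
5 | methyl (1R,4S)-4-[(tert-butyldimethylsilyl)oxy]-1-ethynyl-2,6,6-trimethylcyclohex-2-en-1-yl carbonate (major epimer shown) | CC1=C[C@@H](O[Si](C)(C)C(C)(C)C)CC(C)(C)[C@@]1(OC(=O)OC)C#C | intermediate
6 | tert-butyldimethyl{[(1S)-3,5,5-trimethyl-4-[2-(4,4,5,5-tetramethyl-1,3,2-dioxaborolan-2-yl)ethenylidene]cyclohex-2-en-1-yl]oxy}silane (allene axis open) | CC1=C[C@@H](O[Si](C)(C)C(C)(C)C)CC(C)(C)C1=C=CB2OC(C)(C)C(C)(C)O2 | intermediate
7 | but-2-yne | CC#CC | starting material
8 | (E)-2,3-dibromobut-2-ene | C/C(Br)=C(/C)Br | intermediate
9 | tert-butyl{[(1S)-4-[(3E)-4-bromo-3-methylpenta-1,3-dien-1-ylidene]-3,5,5-trimethylcyclohex-2-en-1-yl]oxy}dimethylsilane (vinylallene, not isolated; allene axis open) | CC1=C[C@@H](O[Si](C)(C)C(C)(C)C)CC(C)(C)C1=C=C/C(C)=C(/Br)C | intermediate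
10 | tert-butyl{[(1S)-4-[(2Z)-4-bromo-3-methylpenta-2,4-dien-1-ylidene]-3,5,5-trimethylcyclohex-2-en-1-yl]oxy}dimethylsilane (triene, not isolated; exocyclic alkene geometry open) | CC1=C[C@@H](O[Si](C)(C)C(C)(C)C)CC(C)(C)C1=C/C=C(C)\C(Br)=C | intermediate
11 | tert-butyl{[(3S,6S)-10-bromo-1,5,5,9-tetramethylspiro[5.5]undeca-1,7,9-trien-3-yl]oxy}dimethylsilane | CC1=C[C@@H](O[Si](C)(C)C(C)(C)C)CC(C)(C)[C@]12C=CC(C)=C(Br)C2 | intermediate
12 | tert-butyl{[(3S,6R)-10-bromo-1,5,5,9-tetramethylspiro[5.5]undeca-1,9-dien-3-yl]oxy}dimethylsilane | CC1=C[C@@H](O[Si](C)(C)C(C)(C)C)CC(C)(C)[C@]12CCC(C)=C(Br)C2 | intermediate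
13 | (3S,6R)-10-bromo-1,5,5,9-tetramethylspiro[5.5]undeca-1,9-dien-3-ol | CC1=C[C@@H](O)CC(C)(C)[C@]12CCC(C)=C(Br)C2 | intermediate
14 | (6R)-10-bromo-1,5,5,9-tetramethylspiro[5.5]undeca-1,9-dien-3-one | CC1=CC(=O)CC(C)(C)[C@]12CCC(C)=C(Br)C2 | intermediate
15 | {[(6S)-10-bromo-1,5,5,9-tetramethylspiro[5.5]undeca-1,3,9-trien-3-yl]oxy}trimethylsilane (not isolated) | CC1=CC(O[Si](C)(C)C)=CC(C)(C)[C@]12CCC(C)=C(Br)C2 | intermediate
16 | (4S,6S)-4,10-dibromo-1,5,5,9-tetramethylspiro[5.5]undeca-1,9-dien-3-one | CC1=CC(=O)[C@@H](Br)C(C)(C)[C@]12CCC(C)=C(Br)C2 | intermediate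
17 | (3S,4S,6S)-4,10-dibromo-1,5,5,9-tetramethylspiro[5.5]undeca-1,9-dien-3-ol | CC1=C[C@H](O)[C@@H](Br)C(C)(C)[C@]12CCC(C)=C(Br)C2 | target

Total step count: 11. Longest linear sequence: 10 steps (steps 1–4 and 6–11; step 5 prepares the coupling partner).

Steps most likely to fail

Step 6. The allenylboronate may transmetallate through its propargylic channel or be protodeboronated before it couples, the electrocyclization may need more heat than the dienyl bromide tolerates, and the facial selectivity at C6 may be modest (the minor C6 epimer stays a diastereomer up to 13 and would be removed there). Fallback, setting out from 3 and 8 and returning at 11: Sonogashira coupling of 8 (3 equiv) with ethynyltrimethylsilane (PdCl2(PPh3)2, CuI, iPr2NH, rt) should give (E)-(4-bromo-3-methylpent-3-en-1-yn-1-yl)trimethylsilane F1. K2CO3 in MeOH then gives (E)-4-bromo-3-methylpent-3-en-1-yne F2. Its lithium acetylide (LiN(iPr)2, THF, −78 °C) is added to ketone 3 and the alkoxide is trapped with ClCO2Me to give methyl (1S,4S)-1-[(3E)-4-bromo-3-methylpent-3-en-1-yn-1-yl]-4-[(tert-butyldimethylsilyl)oxy]-2,6,6-trimethylcyclohex-2-en-1-yl carbonate F3. SN2′ hydride delivery from [(Ph3P)CuH]6 (toluene, rt) should convert F3 into vinylallene 9, which on heating in xylene passes through 10 to 11. In this variant C8–C9 is made on a small reagent by an alkyne coupling and the allene by hydride substitution, so no allenylmetal is needed.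

Step 10. The two faces of C4 in the dienol ether differ only through the conformation of the ring B arms beyond the spiro carbon, so the bromination may discriminate poorly, and enolization towards the C1 methyl may compete. Fallback, setting out from 13 and returning at 17: dehydration of 13 with methyl N-(triethylammoniosulfonyl)carbamate (toluene, 60 °C) should give (6S)-10-bromo-1,5,5,9-tetramethylspiro[5.5]undeca-1,3,9-triene F4. N-Bromosuccinimide in wet 1,2-dimethoxyethane at 0 °C should then add bromine to the diene terminus C4 and water to the allylic carbon C3 in an anti sense, giving the trans bromohydrin 17 directly. The trans relationship then follows from the mechanism and steps 9–11 are bypassed.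

Step 11. Kinetic hydride delivery is expected from the face anti to the axial C5 methyl and leads to the cis bromohydrin; the equilibration may be slow or incomplete, and the aluminium alkoxide of the product may close to an epoxide. Fallback, setting out from 16 and returning at 17: iBu2AlH (CH2Cl2, −78 °C) should give the cis bromohydrin (3R,4S,6S)-4,10-dibromo-1,5,5,9-tetramethylspiro[5.5]undeca-1,9-dien-3-ol F5. Mitsunobu inversion with 4-nitrobenzoic acid (PPh3, diisopropyl azodicarboxylate, THF) gives (3S,4S,6S)-4,10-dibromo-1,5,5,9-tetramethylspiro[5.5]undeca-1,9-dien-3-yl 4-nitrobenzoate F6, and K2CO3 in MeOH releases 17.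

Further compounds
F1 | step 6 | (E)-(4-bromo-3-methylpent-3-en-1-yn-1-yl)trimethylsilane | C[Si](C)(C)C#C/C(C)=C(/Br)C
F2 | step 6 | (E)-4-bromo-3-methylpent-3-en-1-yne | C#C/C(C)=C(/Br)C
F3 | step 6 | methyl (1S,4S)-1-[(3E)-4-bromo-3-methylpent-3-en-1-yn-1-yl]-4-[(tert-butyldimethylsilyl)oxy]-2,6,6-trimethylcyclohex-2-en-1-yl carbonate | CC1=C[C@@H](O[Si](C)(C)C(C)(C)C)CC(C)(C)[C@@]1(OC(=O)OC)C#C/C(C)=C(/Br)C
F4 | step 10 | (6S)-10-bromo-1,5,5,9-tetramethylspiro[5.5]undeca-1,3,9-triene | CC1=CC=CC(C)(C)[C@]12CCC(C)=C(Br)C2
F5 | step 11 | (3R,4S,6S)-4,10-dibromo-1,5,5,9-tetramethylspiro[5.5]undeca-1,9-dien-3-ol | CC1=C[C@@H](O)[C@@H](Br)C(C)(C)[C@]12CCC(C)=C(Br)C2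
F6 | step 11 | (3S,4S,6S)-4,10-dibromo-1,5,5,9-tetramethylspiro[5.5]undeca-1,9-dien-3-yl 4-nitrobenzoate | CC1=C[C@H](OC(=O)c3ccc(cc3)[N+](=O)[O-])[C@@H](Br)C(C)(C)[C@]12CCC(C)=C(Br)C2
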